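**Retrosynthetic overview**
1. The target comes from global desilylation, preceded by hydrogenolytic opening of a temporary ring, of a cis-fused 2,6-diaryl-3,7-dioxabicyclo[3.3.0]octane (furofuran). This furofuran already carries the complete, protected erythro glycerol aryl ether side chain.
2. Enabling feature: on the oxolane ring of the target (O9', C7, C8, C8', C9'), the hydroxymethyl group on C8 (C9–O9) and the arylmethyl group on C8' (C7') are cis. O9 can therefore be tied to the benzylic carbon C7'. This C7'–O9 bond serves as the tether and as the temporary second ring (ring B), and through C7' it is the only stereocontrol element.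
3. Key disconnection: cutting C8'–C8 and O9'–C7 of the furofuran leads to an acyclic (E)-cinnamyl ether of an aryl oxiranyl carbinol. In the forward sense a titanocene radical–polar cascade closes ring B first. It then closes ring A, the oxolane of the target, and ring B is opened again one step later.
4. The precursor comes from a Suzuki–Miyaura union of an (E)-alkenylboronate (C7' set by a Sharpless kinetic resolution) with an aryl bromide that bears the side chain (C8'' set by an Evans syn aldol reaction, C7'' corrected by Mitsunobu inversion).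

Key step: step 14

Remark on locants and configuration:
- Lignan numbering is used.
- C7–C8–C9 is the ArCH–CH–CH2OH unit on the 3,5-dimethoxyphenyl ring (Ar2).
- C7'–C8'–C9' is the ArCH2–CH–CH2O unit of the 4-hydroxy-3-methoxybenzyl part (Ar1).
- C7''–C8''–C9'' is the glycerol chain on the third ring (Ar3).
- The target is read as (7R,8S,8'S,7''S,8''R), that is 7,8-trans, 8,8'-cis, with an erythro side chain.
- All four starting materials are taken as commercial.

Step 1
Reactants: 1 4-(benzyloxy)-3-methoxybenzaldehyde
Product: 2 rac-1-[4-(benzyloxy)-3-methoxyphenyl]prop-2-en-1-ol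
Conditions: CH2=CHMgBr (1.2 equiv), THF, 0 °C; aqueous work-up
Reagents that add atoms: vinylmagnesium bromide, C=C[Mg]Br
Why: Grignard 1,2-addition to the aldehyde gives the racemic aryl vinyl carbinol, and no stereocontrol is needed because step 2 resolves it.

Step 2
Reactants: 2 rac-1-[4-(benzyloxy)-3-methoxyphenyl]prop-2-en-1-ol
Product: 3 (S)-[4-(benzyloxy)-3-methoxyphenyl][(2R)-oxiran-2-yl]methanol (erythro epoxy alcohol)
Conditions: Ti(OiPr)4 (0.15 equiv), L-(+)-DIPT (0.18 equiv), t-BuOOH (0.45 equiv, decane), 4 Å MS, CH2Cl2, −20 °C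
Reagents that add atoms: tert-butyl hydroperoxide, CC(C)(C)OO
Why: In this Sharpless kinetic resolution the L-(+)-tartrate catalyst should epoxidise the (R)-carbinol much faster than the (S)-carbinol and from one alkene face, which gives the erythro epoxy alcohol and fixes C7', whereas the oxirane centre C8' is planarised in step 14 and need not be pure.

Step 3
Reactants: 3 (S)-[4-(benzyloxy)-3-methoxyphenyl][(2R)-oxiran-2-yl]methanol
Product: 4 (2R)-2-{(S)-[4-(benzyloxy)-3-methoxyphenyl](prop-2-yn-1-yloxy)methyl}oxirane
Conditions: propargyl bromide (1.5 equiv), Bu4NI (cat.), NaH (1.2 equiv, added last), THF, 0 °C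
Reagents that add atoms: propargyl bromide, C#CCBr
Why: Williamson etherification of the secondary alkoxide with the reactive propargylic bromide at low temperature should outrun Payne rearrangement and touches neither stereocentre.

Step 4
Reactants: 4 (2R)-2-{(S)-[4-(benzyloxy)-3-methoxyphenyl](prop-2-yn-1-yloxy)methyl}oxirane
Product: 5 pinacol ester of (E)-3-{(S)-[4-(benzyloxy)-3-methoxyphenyl][(2R)-oxiran-2-yl]methoxy}prop-1-enylboronic acid
Conditions: HBpin (1.5 equiv), Cy2BH (10 mol %), THF, rt
Reagents that add atoms: pinacolborane, CC1(C)OBOC1(C)C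
Why: Dialkylborane-catalysed syn hydroboration of the terminal alkyne places boron on the terminal carbon and should give the (E)-alkenylboronate without touching the oxirane.

Step 5
Reactants: 6 vanillin
Product: 7 3-methoxy-4-(triisopropylsilyloxy)benzaldehyde
Conditions: TIPSCl (1.1 equiv), imidazole (1.1 equiv), DMF, rt
Reagents that add atoms: chlorotriisopropylsilane, CC(C)[Si](Cl)(C(C)C)C(C)C
Why: Imidazole-promoted silyl ether formation installs a phenol protecting group that survives base, hydride, trivalent titanium and hydrogenation and keeps ring Ar3 non-phenolic in step 15.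

Step 6
Reactants: 8 4-bromo-2,6-dimethoxyphenol
Product: 9 (4-bromo-2,6-dimethoxyphenoxy)acetic acid
Conditions: BrCH2CO2H (1.2 equiv), NaOH (aq), 90 °C; then HCl (aq) to pH 2
Reagents that add atoms: bromoacetic acid, OC(=O)CBr
Why: Williamson ether synthesis of the phenoxide with bromoacetate gives the aryloxyacetic acid directly, and the aryl bromide is inert to aqueous base.

Step 7
Reactants: 9 (4-bromo-2,6-dimethoxyphenoxy)acetic acid; 10 (S)-4-benzyl-1,3-oxazolidin-2-one
Product: 12 (4S)-4-benzyl-3-[(4-bromo-2,6-dimethoxyphenoxy)acetyl]-1,3-oxazolidin-2-one, via mixed pivalic anhydride 11 (not isolated)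
Conditions: PivCl (1.05 equiv), Et3N (2.2 equiv), THF, −20 °C; then 10, LiCl (1.1 equiv), rt
Reagents that add atoms: none
Why: N-Acylation of the oxazolidinone through the mixed pivalic anhydride attaches the Evans auxiliary without strong base, and attack occurs at the less hindered aryloxyacetyl carbonyl group.

Step 8
Reactants: 12 (4S)-4-benzyl-3-[(4-bromo-2,6-dimethoxyphenoxy)acetyl]-1,3-oxazolidin-2-one; 7 3-methoxy-4-(triisopropylsilyloxy)benzaldehyde
Product: 15 syn aldol adduct (4S)-4-benzyl-3-[(2S,3R)-2-(4-bromo-2,6-dimethoxyphenoxy)-3-hydroxy-3-(3-methoxy-4-triisopropylsilyloxyphenyl)propanoyl]-1,3-oxazolidin-2-one, via boron enolate 13 (not isolated), via boron aldolate 14 (not isolated)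
Conditions: Bu2BOTf (1.1 equiv), Et3N (1.3 equiv), CH2Cl2, −78 to 0 °C; then 7, −78 to 0 °C; then H2O2, MeOH, pH 7 buffer, 0 °C
Reagents that add atoms: none
Why: In this Evans syn aldol reaction the (Z)-boron enolate reacts through a closed chair transition state on the face away from the benzyl group of the (S)-auxiliary, which sets C8'' in its final configuration and C7'' as the threo epimer that step 10 inverts.

Step 9
Reactants: 15 syn aldol adduct
Product: 16 threo diol (1R,2R)-2-(4-bromo-2,6-dimethoxyphenoxy)-1-(3-methoxy-4-triisopropylsilyloxyphenyl)propane-1,3-diol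
Conditions: LiBH4 (2 equiv), MeOH (2 equiv), THF, 0 °C
Reagents that add atoms: none
Why: Reductive cleavage of the N-acyl oxazolidinone with LiBH4 turns the acyl carbon into C9''H2OH, touches no stereocentre, and at 0 °C should be faster than retro-aldol cleavage.

Step 10
Reactants: 16 threo diol
Product: 17 erythro bis(4-nitrobenzoate) of (1S,2R)-2-(4-bromo-2,6-dimethoxyphenoxy)-1-(3-methoxy-4-triisopropylsilyloxyphenyl)propane-1,3-diol
Conditions: 4-O2NC6H4CO2H (3 equiv), PPh3 (3 equiv), DIAD (3 equiv), THF, 0 °C to rt
Reagents that add atoms: 4-nitrobenzoic acid, OC(=O)c1ccc(cc1)[N+](=O)[O-]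
Why: In this Mitsunobu reaction the primary alcohol is simply esterified while the secondary benzylic alcohol is displaced by carboxylate in an SN2 process with inversion, which converts threo (7''R) into the required erythro (7''S).

Step 11
Reactants: 17 erythro bis(4-nitrobenzoate)
Product: 18 erythro diol (1S,2R)-2-(4-bromo-2,6-dimethoxyphenoxy)-1-(3-methoxy-4-triisopropylsilyloxyphenyl)propane-1,3-diol
Conditions: K2CO3 (0.2 equiv), MeOH/THF, 0 °C
Reagents that add atoms: none
Why: Base-catalysed transesterification cleaves the activated 4-nitrobenzoates at the acyl carbon, so no bond to a stereocentre is broken, and the hindered aryl TIPS ether should survive the short, cold treatment.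

Step 12
Reactants: 18 erythro diol
Product: 19 5-bromo-2-{[(1S,2R)-1,3-bis(tert-butyldimethylsilyloxy)-1-(3-methoxy-4-triisopropylsilyloxyphenyl)propan-2-yl]oxy}-1,3-dimethoxybenzene
Conditions: TBSOTf (2.5 equiv), 2,6-lutidine (3 equiv), CH2Cl2, 0 °C
Reagents that add atoms: tert-butyldimethylsilyl triflate, CC(C)(C)[Si](C)(C)OS(=O)(=O)C(F)(F)F
Why: Silyl triflate silylation protects both alcohols as ethers that resist trivalent titanium, iodine and hydrogenation, and the bulky group on O7'' shields this benzylic C–O bond in step 15.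

Step 13
Reactants: 19 side-chain aryl bromide; 5 (E)-alkenylboronate
Product: 20 (2R)-2-{(S)-[4-(benzyloxy)-3-methoxyphenyl][(E)-3-(Ar2)prop-2-en-1-yloxy]methyl}oxirane, in which Ar2 is 3,5-dimethoxyphenyl bearing at C4 the (1S,2R)-1,3-bis(TBSO)-1-(3-methoxy-4-TIPSO-phenyl)propan-2-yloxy group
Conditions: Pd(OAc)2 (5 mol %), SPhos (10 mol %), K3PO4 (2 equiv), THF/H2O 10:1, 50 °C
Reagents that add atoms: none
Why: Suzuki–Miyaura coupling joins the two halves with retention of the E geometry under conditions that spare oxirane and silyl ethers, and any minor enantiomer of 5 becomes a separable diastereomer here.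

Step 14
Reactants: 20 epoxy cinnamyl ether
Product: 23 furofuran (1R,3aS,4R,6aS)-1-[4-(benzyloxy)-3-methoxyphenyl]-4-(Ar2)tetrahydro-1H,3H-furo[3,4-c]furan [(7R,8S,7'R,8'S); Ar2 as in 20], via bis-titanium oxolane 21 (not isolated), via benzylic iodide 22 (not isolated)
Conditions: Cp2TiCl2 (2.5 equiv), Zn dust, THF, rt (gives Cp2TiCl), filtered solution added slowly to 20 in THF (0.02 M), rt; then I2 (1.3 equiv), THF, rt to 50 °C
Reagents that add atoms: none
Why: Cp2TiCl (trivalent titanium) transfers one electron to the oxirane, the C8'–O bond breaks towards the more substituted secondary radical at C8' while O9' stays bound as a titanium alkoxide, the radical adds to C8 of the styrene, the benzylic C7 radical is caught by a second Cp2TiCl (21), iodine converts the C7–Ti bond into a labile benzylic iodide (22) and the alkoxide O9' displaces it, so that C8'–C8 and O9'–C7 are both made in one flask and an acyclic core with one relevant stereocentre becomes a bicycle with four. The closest known reaction type is the titanocene-mediated radical cyclisation of cinnamyl ethers of aryl oxiranyl carbinols with iodine termination, an established entry to furofuran lignans. Ring B (C7', O9, C9, C8, C8') closes 5-exo-trig by radical addition, and ring A (O9', C7, C8, C8', C9'), the oxolane of the target, closes 5-exo-tet by nucleophilic substitution. C8' is planarised, so C7' alone controls: in the chair-like transition state of the hexenyl-type radical the aryl group on C7' is pseudo-equatorial, which places the CH2O[Ti] arm on C8' trans to it, and the 1,5-cis preference of 1-substituted hexenyl radicals places the C8 side arm cis to that arm (cis ring fusion, the only geometry from which ring A can close). C7 is set in the substitution: the iodide epimers interconvert by iodide exchange and by ionisation assisted by the trialkoxyphenyl ring, and closure with the aryl group on the convex face is the less hindered path, which should give the 7,8-trans (exo) product. The step needs regioselective oxirane opening (secured by the higher stability of the secondary radical), 5-exo rather than 6-endo addition (secured by the aryl group on C7, which stabilises the exo radical) and cyclisation faster than capture of the C8' radical by titanium (secured by the fast addition to a styrene, dilution and slow addition of the reagent), while silyl ethers, aryl ethers and the benzyl ether are inert to the reagent.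

Step 15
Reactants: 23 furofuran
Product: 25 tris-silyl ether of the target [(7R,8S,8'S)-oxolane with free Ar1 phenol and free C9 alcohol], via debenzylated furofuran 24 (not isolated)
Conditions: H2 (3 bar), Pd/C (10 wt %), EtOAc/EtOH, rt, stopped after uptake of 2 equiv H2
Reagents that add atoms: none
Why: In this heterogeneous hydrogenolysis the aryl benzyl ether falls first (24), after which C7'–O9 is the only benzylic C–O bond that is para to a free phenol and still part of the strained bicycle, so it should be cleaved (the reaction type known for pinoresinol to lariciresinol) in preference to C7–O9' (non-phenolic, 4-O-alkylated ring) and C7''–OTBS (hindered silyl ether), which deletes the temporary stereocentre C7' and frees C9–OH.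

Step 16
Reactants: 25 tris-silyl ether of the target
Product: 26 target, (7R,8S,8'S,7''S,8''R)-sesquilignan CNP0170225.1
Conditions: TBAF (4 equiv), AcOH (4 equiv), THF, 0 °C to rt
Reagents that add atoms: none
Why: Fluoride-mediated desilylation buffered with acetic acid removes the aryl TIPS ether and both TBS ethers in one operation and stays too mild for quinone methide formation or epimerisation at C7 or C7''.

**Compound list**
1 | 4-(benzyloxy)-3-methoxybenzaldehyde | COc1cc(C=O)ccc1OCc1ccccc1 | starting material
2 | rac-1-[4-(benzyloxy)-3-methoxyphenyl]prop-2-en-1-ol | COc1cc(C(O)C=C)ccc1OCc1ccccc1 | intermediate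
3 | (S)-[4-(benzyloxy)-3-methoxyphenyl][(2R)-oxiran-2-yl]methanol | COc1cc([C@H](O)[C@H]2CO2)ccc1OCc1ccccc1 | intermediate
4 | (2R)-2-{(S)-[4-(benzyloxy)-3-methoxyphenyl](prop-2-yn-1-yloxy)methyl}oxirane | COc1cc([C@H](OCC#C)[C@H]2CO2)ccc1OCc1ccccc1 | intermediate
5 | pinacol (E)-3-{(S)-[4-(benzyloxy)-3-methoxyphenyl][(2R)-oxiran-2-yl]methoxy}prop-1-enylboronate | COc1cc([C@H](OC/C=C/B2OC(C)(C)C(C)(C)O2)[C@H]2CO2)ccc1OCc1ccccc1 | intermediate
6 | vanillin | COc1cc(C=O)ccc1O | starting material
7 | 3-methoxy-4-(triisopropylsilyloxy)benzaldehyde | COc1cc(C=O)ccc1O[Si](C(C)C)(C(C)C)C(C)C | intermediate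
8 | 4-bromo-2,6-dimethoxyphenol | COc1cc(Br)cc(OC)c1O | starting material
9 | (4-bromo-2,6-dimethoxyphenoxy)acetic acid | COc1cc(Br)cc(OC)c1OCC(=O)O | intermediate
10 | (S)-4-benzyl-1,3-oxazolidin-2-one | O=C1N[C@@H](Cc2ccccc2)CO1 | starting material
11 | (4-bromo-2,6-dimethoxyphenoxy)acetic pivalic anhydride | COc1cc(Br)cc(OC)c1OCC(=O)OC(=O)C(C)(C)C | intermediate
12 | (4S)-4-benzyl-3-[(4-bromo-2,6-dimethoxyphenoxy)acetyl]-1,3-oxazolidin-2-one | COc1cc(Br)cc(OC)c1OCC(=O)N1[C@@H](Cc2ccccc2)COC1=O | intermediate
13 | (Z)-dibutylboron enolate of 12 | COc1cc(Br)cc(OC)c1O/C=C(\OB(CCCC)CCCC)N1[C@@H](Cc2ccccc2)COC1=O | intermediate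
14 | dibutylboron aldolate of 15 | COc1cc(Br)cc(OC)c1O[C@H](C(=O)N1[C@@H](Cc2ccccc2)COC1=O)[C@H](OB(CCCC)CCCC)c1ccc(O[Si](C(C)C)(C(C)C)C(C)C)c(OC)c1 | intermediate
15 | (2S,3R) syn aldol adduct on the (4S)-auxiliary | COc1cc(Br)cc(OC)c1O[C@H](C(=O)N1[C@@H](Cc2ccccc2)COC1=O)[C@H](O)c1ccc(O[Si](C(C)C)(C(C)C)C(C)C)c(OC)c1 | intermediate
16 | (1R,2R) threo diol | COc1cc(Br)cc(OC)c1O[C@H](CO)[C@H](O)c1ccc(O[Si](C(C)C)(C(C)C)C(C)C)c(OC)c1 | intermediate
17 | (1S,2R) erythro bis(4-nitrobenzoate) | COc1cc(Br)cc(OC)c1O[C@H](COC(=O)c1ccc(cc1)[N+](=O)[O-])[C@@H](OC(=O)c1ccc(cc1)[N+](=O)[O-])c1ccc(O[Si](C(C)C)(C(C)C)C(C)C)c(OC)c1 | intermediate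
18 | (1S,2R) erythro diol | COc1cc(Br)cc(OC)c1O[C@H](CO)[C@@H](O)c1ccc(O[Si](C(C)C)(C(C)C)C(C)C)c(OC)c1 | intermediate
19 | (1S,2R) erythro bis-TBS ether, aryl bromide | COc1cc(Br)cc(OC)c1O[C@H](CO[Si](C)(C)C(C)(C)C)[C@@H](O[Si](C)(C)C(C)(C)C)c1ccc(O[Si](C(C)C)(C(C)C)C(C)C)c(OC)c1 | intermediate
20 | (E)-cinnamyl ether of the aryl oxiranyl carbinol (cascade precursor) | COc1cc([C@H](OC/C=C/c2cc(OC)c(O[C@H](CO[Si](C)(C)C(C)(C)C)[C@@H](O[Si](C)(C)C(C)(C)C)c3ccc(O[Si](C(C)C)(C(C)C)C(C)C)c(OC)c3)c(OC)c2)[C@H]2CO2)ccc1OCc1ccccc1 | intermediate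
21 | ring B oxolane with C7–TiClCp2 and O9'–TiClCp2 (C7 undefined) | COc1cc([C@@H]2OC[C@@H](C([Ti](Cl)(C3C=CC=C3)C3C=CC=C3)c3cc(OC)c(O[C@H](CO[Si](C)(C)C(C)(C)C)[C@@H](O[Si](C)(C)C(C)(C)C)c4ccc(O[Si](C(C)C)(C(C)C)C(C)C)c(OC)c4)c(OC)c3)[C@H]2CO[Ti](Cl)(C2C=CC=C2)C2C=CC=C2)ccc1OCc1ccccc1 | intermediate
22 | ring B oxolane with C7–I and O9'–TiClCp2 (C7 undefined) | COc1cc([C@@H]2OC[C@@H](C(I)c3cc(OC)c(O[C@H](CO[Si](C)(C)C(C)(C)C)[C@@H](O[Si](C)(C)C(C)(C)C)c4ccc(O[Si](C(C)C)(C(C)C)C(C)C)c(OC)c4)c(OC)c3)[C@H]2CO[Ti](Cl)(C2C=CC=C2)C2C=CC=C2)ccc1OCc1ccccc1 | intermediate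
23 | (7R,8S,7'R,8'S) furofuran, O-benzyl, tris-silyl | COc1cc([C@@H]2OC[C@@H]3[C@H]2CO[C@H]3c2cc(OC)c(O[C@H](CO[Si](C)(C)C(C)(C)C)[C@@H](O[Si](C)(C)C(C)(C)C)c3ccc(O[Si](C(C)C)(C(C)C)C(C)C)c(OC)c3)c(OC)c2)ccc1OCc1ccccc1 | intermediate
24 | debenzylated furofuran (free Ar1 phenol) | COc1cc([C@@H]2OC[C@@H]3[C@H]2CO[C@H]3c2cc(OC)c(O[C@H](CO[Si](C)(C)C(C)(C)C)[C@@H](O[Si](C)(C)C(C)(C)C)c3ccc(O[Si](C(C)C)(C(C)C)C(C)C)c(OC)c3)c(OC)c2)ccc1O | intermediate
25 | tris-silyl ether of the target | COc1cc(C[C@@H]2CO[C@@H](c3cc(OC)c(O[C@H](CO[Si](C)(C)C(C)(C)C)[C@@H](O[Si](C)(C)C(C)(C)C)c4ccc(O[Si](C(C)C)(C(C)C)C(C)C)c(OC)c4)c(OC)c3)[C@@H]2CO)ccc1O | intermediate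
26 | CNP0170225.1 | COc1cc(C[C@@H]2CO[C@@H](c3cc(OC)c(O[C@H](CO)[C@@H](O)c4ccc(O)c(OC)c4)c(OC)c3)[C@@H]2CO)ccc1O | target

**Step count and risks**
Total step count: 16.
Longest linear sequence: 11 steps (steps 6 to 16, from 8).

Steps most likely to fail:

Step 14. After the carbon–carbon bond is made, the termination may go astray. The benzylic titanium species may be protonated before iodine acts, or the displacement at C7 may be slow or stereorandom.
The fallback sets out from 20 and comes back at 23, and it separates the two bond formations.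
- The titanocene cyclisation and iodination are run as before. The mixture is then quenched with aqueous NaHCO3/Na2S2O3, so that the labile iodide 22 is hydrolysed and the ring B oxolane 1,4-diol F1 is isolated.
- Ring A is then closed in a separate acid-catalysed dehydrative etherification (camphorsulfonic acid cat., CH2Cl2, 0 °C). This runs through the trialkoxybenzyl cation under thermodynamic control and should funnel both C7 epimers into the exo-aryl furofuran 23.

Step 15. The hydrogenolysis may stall at the debenzylated furofuran. If forced, it may lose site selectivity, with cleavage of C7–O9' in ring A or of the C7''–O bond.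
The fallback sets out from 23 and comes back at 25, and it replaces surface hydrogenolysis by ionic hydrogenation through a benzylic cation.
- Et3SiH and BF3·OEt2 in CH2Cl2 at −78 °C should ionise C7'–O9 selectively. The 3,4-dialkoxyphenyl ring on C7' stabilises a cation better than the 3,5-dimethoxyphenyl ring on C7, whose 4-alkoxy group is twisted out of conjugation. It also does so better than C7'', which is deactivated by the neighbouring aryloxy group and the silyloxyaryl ring.
- This gives the O-benzyl ring-opened alcohol F2.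
- A short hydrogenolysis (H2 1 atm, Pd/C, EtOAc) then removes only the aryl benzyl ether to give 25.

Step 10. The electron-rich benzylic alcohol may react partly by ionisation, with loss of stereospecificity, or by elimination to the enol ether.
The fallback sets out from 16 and comes back at 19, and it inverts C7'' by a redox sequence instead of a substitution.
- TBSCl/imidazole silylates the primary alcohol selectively to the threo mono-TBS ether F3.
- Dess–Martin periodinane gives the α-aryloxy ketone F4.
- Chelation-controlled reduction with Zn(BH4)2 (Et2O, −78 °C) should deliver hydride to the open face of the chelate between the ketone oxygen and O8'' to give the erythro mono-TBS alcohol F5.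
- TBSOTf/2,6-lutidine then gives 19.

**Further compounds**
F1 | step 14 | ring B oxolane 1,4-diol (C7–OH undefined, C9'–OH) | COc1cc([C@@H]2OC[C@@H](C(O)c3cc(OC)c(O[C@H](CO[Si](C)(C)C(C)(C)C)[C@@H](O[Si](C)(C)C(C)(C)C)c4ccc(O[Si](C(C)C)(C(C)C)C(C)C)c(OC)c4)c(OC)c3)[C@H]2CO)ccc1OCc1ccccc1
F2 | step 15 | O-benzyl ring-opened alcohol (benzyl ether of 25) | COc1cc(C[C@@H]2CO[C@@H](c3cc(OC)c(O[C@H](CO[Si](C)(C)C(C)(C)C)[C@@H](O[Si](C)(C)C(C)(C)C)c4ccc(O[Si](C(C)C)(C(C)C)C(C)C)c(OC)c4)c(OC)c3)[C@@H]2CO)ccc1OCc1ccccc1
F3 | step 10 | threo mono-TBS ether | COc1cc(Br)cc(OC)c1O[C@H](CO[Si](C)(C)C(C)(C)C)[C@H](O)c1ccc(O[Si](C(C)C)(C(C)C)C(C)C)c(OC)c1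
F4 | step 10 | α-aryloxy ketone | COc1cc(Br)cc(OC)c1O[C@H](CO[Si](C)(C)C(C)(C)C)C(=O)c1ccc(O[Si](C(C)C)(C(C)C)C(C)C)c(OC)c1
F5 | step 10 | erythro mono-TBS alcohol | COc1cc(Br)cc(OC)c1O[C@H](CO[Si](C)(C)C(C)(C)C)[C@@H](O)c1ccc(O[Si](C(C)C)(C(C)C)C(C)C)c(OC)c1
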